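The C5–C6 bond of ring B is the disconnection on which the route rests. C10 is a quaternary carbon of ring A that sits para to the C3 oxygen and carries two constitutionally identical arms (C1–C2 and C5–C4), so ring A maps onto an achiral 4-methyl-4-alkylcyclohexa-2,5-dienone. A chiral triazolium carbene turns a side-chain aldehyde (C6) into an acyl anion equivalent that attacks C5 of one arm only: one operation closes ring B, fixes the C10 configuration and, after equilibration at C5, the trans ring fusion. The precursor is therefore the dienone bearing a CH2–C(dioxolane)–CH2–CHO chain (C9–C8–C7–C6) on its quaternary carbon.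

Key step: step 8

Remark: eudesmane numbering is used throughout (ring A = C1–C5 plus C10, ring B = C5–C10, β = the face of the C10 methyl); the sense of arm selection by the carbene is assigned by analogy, so the catalyst antipode that gives the 10β-methyl series is assumed, both antipodes being accessible from the enantiomers of cis-1-amino-2-indanol.

Step 1
Reactants: 1 2-methylpent-4-enal (racemic); 2 methyl vinyl ketone
Product: 3 4-allyl-4-methylcyclohex-2-en-1-one (racemic)
Conditions: conc. H2SO4 (cat.), toluene, 45 °C then reflux (Dean–Stark)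
Reagents that add atoms: none
Why: Acid-catalysed Robinson annulation (Michael addition of the aldehyde enol to the enone, then aldol condensation) is the standard entry from an α-branched aldehyde to a 4,4-disubstituted cyclohexenone, and the racemic quaternary centre is immaterial because step 2 makes that carbon non-stereogenic.

Step 2
Reactants: 3 4-allyl-4-methylcyclohex-2-en-1-one
Product: 4 4-allyl-4-methylcyclohexa-2,5-dien-1-one
Conditions: DDQ, 1,4-dioxane, reflux
Reagents that add atoms: none
Why: Quinone dehydrogenation of the enone through its dienol should give the cross-conjugated dienone, which cannot aromatise because C4 is quaternary and whose two enone arms are now equivalent.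

Step 3
Reactants: 4 4-allyl-4-methylcyclohexa-2,5-dien-1-one
Product: 5 2-(1-methyl-4-oxocyclohexa-2,5-dien-1-yl)acetaldehyde
Conditions: O3 (1 equiv, Sudan Red 7B end point), CH2Cl2–MeOH, −78 °C; Me2S, −78 °C → rt
Reagents that add atoms: ozone, [O-][O+]=O
Why: Ozonolysis with reductive work-up should cleave only the isolated terminal alkene, which reacts far faster than the electron-poor dienone double bonds, the dye marking its consumption.

Step 4
Reactants: 5 2-(1-methyl-4-oxocyclohexa-2,5-dien-1-yl)acetaldehyde; 6 allyl bromide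
Product: 7 4-(2-hydroxypent-4-en-1-yl)-4-methylcyclohexa-2,5-dien-1-one (racemic)
Conditions: Zn dust, THF–sat. aq. NH4Cl, 0 °C → rt
Reagents that add atoms: none
Why: Aqueous Barbier allylation should add the allylzinc species to the aldehyde only, the cross-conjugated dienone carbonyl being much less electrophilic, and the racemic carbinol centre is oxidised away in step 5.

Step 5
Reactants: 7 4-(2-hydroxypent-4-en-1-yl)-4-methylcyclohexa-2,5-dien-1-one
Product: 8 4-methyl-4-(2-oxopent-4-en-1-yl)cyclohexa-2,5-dien-1-one
Conditions: Dess–Martin periodinane, pyridine, CH2Cl2, 0 °C; crude product used at once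
Reagents that add atoms: none
Why: Dess–Martin oxidation under buffered, non-basic conditions should give the β,γ-unsaturated ketone without conjugating the alkene or triggering enolate Michael addition to the dienone.

Step 6
Reactants: 8 4-methyl-4-(2-oxopent-4-en-1-yl)cyclohexa-2,5-dien-1-one
Product: 9 4-methyl-4-{[2-(prop-2-en-1-yl)-1,3-dioxolan-2-yl]methyl}cyclohexa-2,5-dien-1-one
Conditions: (TMSOCH2)2, TMSOTf (cat.), CH2Cl2, −78 °C; pyridine quench
Reagents that add atoms: 1,2-bis(trimethylsilyloxy)ethane, C[Si](C)(C)OCCO[Si](C)(C)C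
Why: Silyl triflate-catalysed ketalisation with the bis-silyl ether (Noyori conditions) should protect the saturated ketone at −78 °C, leave the conjugated dienone carbonyl untouched and not migrate the β,γ double bond.

Step 7
Reactants: 9 4-methyl-4-{[2-(prop-2-en-1-yl)-1,3-dioxolan-2-yl]methyl}cyclohexa-2,5-dien-1-one
Product: 10 2-{2-[(1-methyl-4-oxocyclohexa-2,5-dien-1-yl)methyl]-1,3-dioxolan-2-yl}acetaldehyde
Conditions: O3 (1 equiv, Sudan Red 7B end point), CH2Cl2, −78 °C; PPh3, −78 °C → rt; used without storage
Reagents that add atoms: ozone, [O-][O+]=O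
Why: Chemoselective ozonolysis of the terminal alkene as in step 3, with a neutral reductive work-up so that the β-ketal aldehyde should not lose a ketal oxygen by β-elimination.

Step 8
Reactants: 10 2-{2-[(1-methyl-4-oxocyclohexa-2,5-dien-1-yl)methyl]-1,3-dioxolan-2-yl}acetaldehyde
Product: 12 (5α,10β)-8,8-(ethylenedioxy)-11,12,13,15-tetranoreudesm-1-ene-3,6-dione (trans-fused), via cis-fused 5β-dione 11 (not isolated)
Conditions: 2-(pentafluorophenyl)-5a,10b-dihydro-4H,6H-indeno[2,1-b][1,2,4]triazolo[4,3-d][1,4]oxazin-2-ium tetrafluoroborate (single antipode, 20 mol%), KN(SiMe3)2 (20 mol%), toluene, rt; then DBU (0.2 equiv), 0 °C → rt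
Reagents that add atoms: none
Why: The carbene adds to the C6 aldehyde and proton transfer gives the nucleophilic enaminol (acyl anion equivalent), which adds to C5, the β-carbon of one enone arm, before proton transfer and loss of the carbene release the 1,4-diketone. The closest known reaction type is the asymmetric intramolecular Stetter desymmetrisation of 4,4-disubstituted cyclohexadienones with chiral triazolium carbenes, applied here to an all-carbon tether whose gem-dialkoxy C8 should favour folding (Thorpe–Ingold effect). Ring B closes in the 6-exo-trig mode. C10 is set by the catalyst, which chooses between the two enantiotopic arms, whereas C5 is first set cis by the tether (C6 must arrive on the face that carries C9) and is then inverted through the C6 enolate under the amidine base to the trans ring fusion, the isomer expected to be favoured by analogy with the base isomerisation of cis-fused angularly methylated decalindiones and 6-oxo-5β-steroids. The step needs arm selectivity, which only the catalyst can supply because the dienone is Cs-symmetric and the ketal achiral, and it needs acylation to outrun aldehyde enolisation, which the non-enolisable dienone and the hindered C7 methylene next to the ketal carbon should secure.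

Step 9
Reactants: 12 (5α,10β)-8,8-(ethylenedioxy)-11,12,13,15-tetranoreudesm-1-ene-3,6-dione
Product: 13 (5α,6β,10β)-8,8-(ethylenedioxy)-6-hydroxy-11,12,13,15-tetranoreudesm-1-en-3-one
Conditions: NaBH4, MeOH–CH2Cl2 (1:1), −78 °C
Reagents that add atoms: none
Why: Low-temperature borohydride reduction should discriminate the saturated C6 ketone from the conjugated C3 enone, and hydride should enter from the α face, because the β face is screened by the axial C10 methyl and the axial ketal oxygen, giving the axial 6β-alcohol.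

Step 10
Reactants: 13 (5α,6β,10β)-8,8-(ethylenedioxy)-6-hydroxy-11,12,13,15-tetranoreudesm-1-en-3-one
Product: 15 (5α,10β)-8,8-(ethylenedioxy)-11,12,13,15-tetranoreudesma-1,6-dien-3-one, via 6β-sulfamate ester 14 (not isolated)
Conditions: Burgess reagent (methyl N-(triethylammoniosulfonyl)carbamate), toluene, rt then 70 °C
Reagents that add atoms: none
Why: Burgess dehydration is a stereospecific syn elimination (Ei) of the sulfamate ester, and in the trans-fused ring B only H-7β is cis to the axial 6β-oxygen (H-5 is α and antiperiplanar), so the alkene should form at C6=C7, which removes the C6 oxygen and leaves C8 as an allylic ketal.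

Step 11
Reactants: 15 (5α,10β)-8,8-(ethylenedioxy)-11,12,13,15-tetranoreudesma-1,6-dien-3-one
Product: 16 (4βH,5α,10β)-8,8-(ethylenedioxy)-11,12,13-trinoreudesma-1,6-dien-3-one (4α-methyl)
Conditions: LiN(i-Pr)2, THF, −78 °C; MeI, −78 → −30 °C
Reagents that add atoms: iodomethane, CI
Why: Kinetic α′-deprotonation of the enone can only occur at C4 (C2 is vinylic, C10 quaternary) and C-methylation of the cross-conjugated lithium enolate should occur anti to the axial C10 methyl (4α-methyl), a configuration that is immaterial because C4 is re-enolised in step 12.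

Step 12
Reactants: 16 (4βH,5α,10β)-8,8-(ethylenedioxy)-11,12,13-trinoreudesma-1,6-dien-3-one
Product: 17 (5α,10β)-8,8-(ethylenedioxy)-4α-hydroxy-11,12,13-trinoreudesma-1,6-dien-3-one (4β-methyl)
Conditions: NaN(SiMe3)2, THF, −78 °C; 2-(phenylsulfonyl)-3-phenyloxaziridine, −78 °C; AcOH quench
Reagents that add atoms: 2-(phenylsulfonyl)-3-phenyloxaziridine, O=S(=O)(N1OC1c1ccccc1)c1ccccc1
Why: Davis hydroxylation of the tetrasubstituted sodium enolate should deliver oxygen to the α face of C4, anti to the C10 methyl that is 1,3-diaxial to the β face, setting 4α-OH and 4β-CH3.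

Step 13
Reactants: 17 (5α,10β)-8,8-(ethylenedioxy)-4α-hydroxy-11,12,13-trinoreudesma-1,6-dien-3-one
Product: 18 (5α,10β)-8,8-(ethylenedioxy)-4α-hydroxy-11,12,13-trinoreudesman-3-one
Conditions: H2 (1 atm), Pd/C, EtOAc, Et3N (trace), rt
Reagents that add atoms: none
Why: Heterogeneous catalytic hydrogenation should saturate the enone C1=C2 and the disubstituted C6=C7 in one operation without touching a stereocentre, the amine suppressing hydrogenolysis and acid-catalysed opening of the allylic ketal.

Step 14
Reactants: 18 (5α,10β)-8,8-(ethylenedioxy)-4α-hydroxy-11,12,13-trinoreudesman-3-one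
Product: 20 (5α,10β)-3α,4α-dihydroxy-11,12,13-trinoreudesman-8-one, via 3α,4α-diol ketal 19 (not isolated)
Conditions: LiBH(s-Bu)3 (3 equiv), THF, −78 °C; then 2 M aq. HCl, THF, rt
Reagents that add atoms: water, O
Why: Equatorial hydride delivery by the bulky trialkylborohydride to the C3 ketone next to the quaternary C4 should give the axial 3α-alcohol cis to the 4α-hydroxyl (as in reductions of 4,4-disubstituted 3-oxo terpenoids), and the acidic work-up hydrolyses the dioxolane to the C8 ketone.

Step 15
Reactants: 20 (5α,10β)-3α,4α-dihydroxy-11,12,13-trinoreudesman-8-one; 21 angelic acid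
Product: 23 (5α,10β)-3α-angeloyloxy-4α-hydroxy-11,12,13-trinoreudesman-8-one, via angelic trichlorobenzoic anhydride 22 (not isolated)
Conditions: 2,4,6-trichlorobenzoyl chloride, Et3N, toluene, rt; then the diol, toluene, 80 °C
Reagents that add atoms: none
Why: Yamaguchi esterification through the sterically biased mixed anhydride should acylate the secondary 3α-hydroxyl only (the tertiary 4-hydroxyl is inert) and, run without a nucleophilic catalyst, should keep the Z geometry that the angeloyl group brings unchanged from the acid.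

Step 16
Reactants: 23 (5α,10β)-3α-angeloyloxy-4α-hydroxy-11,12,13-trinoreudesman-8-one
Product: 24 (5α,10β)-4α-acetoxy-3α-angeloyloxy-11,12,13-trinoreudesman-8-one
Conditions: Ac2O, TMSOTf (cat.), CH2Cl2, −20 °C
Reagents that add atoms: acetic anhydride, CC(=O)OC(C)=O
Why: Silyl triflate-catalysed acetylation is fast enough for tertiary alcohols at low temperature, so the 4α-hydroxyl should be esterified before acyl migration from O3 or enol acetylation of the C8 ketone can intervene.

Step 17
Reactants: 24 (5α,10β)-4α-acetoxy-3α-angeloyloxy-11,12,13-trinoreudesman-8-one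
Product: 25 (5α,7αH,10β)-4α-acetoxy-3α-angeloyloxy-11-hydroxyeudesman-8-one
Conditions: TiCl4, Bu3N, CH2Cl2, −78 °C; acetone, −78 °C; aq. NH4Cl
Reagents that add atoms: acetone, CC(C)=O
Why: In this titanium-mediated direct crossed aldol (soft enolisation) only the ketone should be enolised at −78 °C, toward C7 because C9 is neopentylic next to the quaternary C10, and the titanium enolate adds to acetone, the new C7 centre (side chain expected equatorial, 7β) disappearing in step 18.

Step 18
Reactants: 25 (5α,7αH,10β)-4α-acetoxy-3α-angeloyloxy-11-hydroxyeudesman-8-one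
Product: 27 (5α,10β)-4α-acetoxy-3α-angeloyloxyeudesm-7(11)-en-8-one, via 11-mesylate 26 (not isolated)
Conditions: MsCl, Et3N, CH2Cl2, 0 °C → rt
Reagents that add atoms: none
Why: Mesylation of the tertiary β-hydroxy ketone (sulfene pathway) followed by E1cB elimination through the C7 enolate can only give the conjugated, tetrasubstituted C7=C11 alkene.

Step 19
Reactants: 27 (5α,10β)-4α-acetoxy-3α-angeloyloxyeudesm-7(11)-en-8-one
Product: 28 (5α,10β)-4α-acetoxy-3α-angeloyloxy-11-hydroperoxyeudesm-6-en-8-one (target, CNP0225062.1)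
Conditions: O2, tetraphenylporphyrin (cat.), visible light, CH2Cl2, 0 °C
Reagents that add atoms: dioxygen, O=O
Why: In the Schenck ene reaction of singlet oxygen with the s-cis enone, oxygen should bond to the β-carbon C11 and hydrogen be taken from C6, the alkyl group geminal to the carbonyl on C7 (gem effect), so the double bond moves to C6=C7 and the tertiary allylic hydroperoxide forms without disturbing C5 or any other stereocentre.

Compound list

1 | 2-methylpent-4-enal (racemic) | C=CCC(C)C=O | starting material
2 | methyl vinyl ketone (but-3-en-2-one) | C=CC(C)=O | starting material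
3 | 4-allyl-4-methylcyclohex-2-en-1-one (racemic) | C=CCC1(C)CCC(=O)C=C1 | intermediate
4 | 4-allyl-4-methylcyclohexa-2,5-dien-1-one | C=CCC1(C)C=CC(=O)C=C1 | intermediate
5 | 2-(1-methyl-4-oxocyclohexa-2,5-dien-1-yl)acetaldehyde | O=CCC1(C)C=CC(=O)C=C1 | intermediate
6 | allyl bromide (3-bromoprop-1-ene) | C=CCBr | starting material
7 | 4-(2-hydroxypent-4-en-1-yl)-4-methylcyclohexa-2,5-dien-1-one (racemic) | C=CCC(O)CC1(C)C=CC(=O)C=C1 | intermediate
8 | 4-methyl-4-(2-oxopent-4-en-1-yl)cyclohexa-2,5-dien-1-one | C=CCC(=O)CC1(C)C=CC(=O)C=C1 | intermediate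
9 | 4-methyl-4-{[2-(prop-2-en-1-yl)-1,3-dioxolan-2-yl]methyl}cyclohexa-2,5-dien-1-one | C=CCC1(CC2(C)C=CC(=O)C=C2)OCCO1 | intermediate
10 | 2-{2-[(1-methyl-4-oxocyclohexa-2,5-dien-1-yl)methyl]-1,3-dioxolan-2-yl}acetaldehyde (key-step precursor) | O=CCC1(CC2(C)C=CC(=O)C=C2)OCCO1 | intermediate
11 | (5β,10β)-8,8-(ethylenedioxy)-11,12,13,15-tetranoreudesm-1-ene-3,6-dione (cis-fused; 5R,10S) | O=C1C=C[C@]2(C)CC3(OCCO3)CC(=O)[C@@H]2C1 | intermediate
12 | (5α,10β)-8,8-(ethylenedioxy)-11,12,13,15-tetranoreudesm-1-ene-3,6-dione (trans-fused; 5S,10S; key-step product) | O=C1C=C[C@]2(C)CC3(OCCO3)CC(=O)[C@H]2C1 | intermediate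
13 | (5α,6β,10β)-8,8-(ethylenedioxy)-6-hydroxy-11,12,13,15-tetranoreudesm-1-en-3-one | O=C1C=C[C@]2(C)CC3(OCCO3)C[C@@H](O)[C@H]2C1 | intermediate
14 | triethylammonium salt of the 6β-O-[N-(methoxycarbonyl)sulfamoyl] derivative of 13 | O=C1C=C[C@]2(C)CC3(OCCO3)C[C@@H](OS(=O)(=O)[N-]C(=O)OC)[C@H]2C1.CC[NH+](CC)CC | intermediate
15 | (5α,10β)-8,8-(ethylenedioxy)-11,12,13,15-tetranoreudesma-1,6-dien-3-one | O=C1C=C[C@]2(C)CC3(OCCO3)C=C[C@H]2C1 | intermediate
16 | (4βH,5α,10β)-8,8-(ethylenedioxy)-11,12,13-trinoreudesma-1,6-dien-3-one (4α-methyl) | O=C1C=C[C@]2(C)CC3(OCCO3)C=C[C@H]2[C@@H]1C | intermediate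
17 | (5α,10β)-8,8-(ethylenedioxy)-4α-hydroxy-11,12,13-trinoreudesma-1,6-dien-3-one (4β-methyl) | O=C1C=C[C@]2(C)CC3(OCCO3)C=C[C@H]2[C@]1(C)O | intermediate
18 | (5α,10β)-8,8-(ethylenedioxy)-4α-hydroxy-11,12,13-trinoreudesman-3-one | O=C1CC[C@]2(C)CC3(OCCO3)CC[C@H]2[C@]1(C)O | intermediate
19 | (5α,10β)-8,8-(ethylenedioxy)-11,12,13-trinoreudesmane-3α,4α-diol | O[C@@H]1CC[C@]2(C)CC3(OCCO3)CC[C@H]2[C@]1(C)O | intermediate
20 | (5α,10β)-3α,4α-dihydroxy-11,12,13-trinoreudesman-8-one | O[C@@H]1CC[C@]2(C)CC(=O)CC[C@H]2[C@]1(C)O | intermediate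
21 | angelic acid ((Z)-2-methylbut-2-enoic acid) | C/C=C(/C)C(=O)O | starting material
22 | (Z)-2-methylbut-2-enoic 2,4,6-trichlorobenzoic anhydride | C/C=C(/C)C(=O)OC(=O)c1c(Cl)cc(Cl)cc1Cl | intermediate
23 | (5α,10β)-3α-angeloyloxy-4α-hydroxy-11,12,13-trinoreudesman-8-one | C/C=C(/C)C(=O)O[C@@H]1CC[C@]2(C)CC(=O)CC[C@H]2[C@]1(C)O | intermediate
24 | (5α,10β)-4α-acetoxy-3α-angeloyloxy-11,12,13-trinoreudesman-8-one | C/C=C(/C)C(=O)O[C@@H]1CC[C@]2(C)CC(=O)CC[C@H]2[C@]1(C)OC(C)=O | intermediate
25 | (5α,7αH,10β)-4α-acetoxy-3α-angeloyloxy-11-hydroxyeudesman-8-one (expected 7β side chain; either C7 epimer serves) | C/C=C(/C)C(=O)O[C@@H]1CC[C@]2(C)CC(=O)[C@@H](C(C)(C)O)C[C@H]2[C@]1(C)OC(C)=O | intermediate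
26 | 11-O-methanesulfonyl derivative of 25 | C/C=C(/C)C(=O)O[C@@H]1CC[C@]2(C)CC(=O)[C@@H](C(C)(C)OS(C)(=O)=O)C[C@H]2[C@]1(C)OC(C)=O | intermediate
27 | (5α,10β)-4α-acetoxy-3α-angeloyloxyeudesm-7(11)-en-8-one | C/C=C(/C)C(=O)O[C@@H]1CC[C@]2(C)CC(=O)C(=C(C)C)C[C@H]2[C@]1(C)OC(C)=O | intermediate
28 | (3R,4S,5R,10R)-4α-acetoxy-3α-angeloyloxy-11-hydroperoxyeudesm-6-en-8-one (CNP0225062.1) | C/C=C(/C)C(=O)O[C@@H]1CC[C@]2(C)CC(=O)C(C(C)(C)OO)=C[C@H]2[C@]1(C)OC(C)=O | target

Total step count: 19.
Longest linear sequence: 19 steps (1 and 2 to 28); 6 and 21 enter as purchased reagents.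

Steps most likely to fail

Step 8. After ring closure, the base-mediated inversion at C5 may stall: the cis/trans equilibrium of this enone-containing decalindione may not lie far enough on the trans side, and enolisation toward C7 instead of C5 can open the β-keto ketal by β-elimination. The fallback rebuilds C5 by hydrogenation instead of equilibration; it sets out from 11 (isolated by omitting the DBU stage) and returns to the route at 18. Reduction of 11 with NaBH4 (MeOH–CH2Cl2, −78 °C), hydride entering the convex β face, should give the cis-fused 6α-alcohol F1. Anti elimination with Martin sulfurane (Ph2S[OC(CF3)2Ph]2, CH2Cl2, rt) toward the antiperiplanar ring-fusion hydrogen should give the 1,5-dien-3-one F2. LiN(i-Pr)2 then MeI methylates the extended enolate at C4 to give the 4α-methyl-1,5-dien-3-one F3. NaN(SiMe3)2 then the Davis oxaziridine hydroxylates C4 anti to the C10 methyl to give the 4α-hydroxy-4β-methyl-1,5-dien-3-one F4. Hydrogenation with [Ir(cod)(PCy3)(py)]PF6 (H2, CH2Cl2), directed by the 4α-hydroxyl and opposed on the β face by both axial methyl groups, should saturate C1=C2 and deliver H-5α, giving 18.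

Step 10. Ionisation of the hindered axial sulfamate (E1 with hydride or methyl shift) or anti elimination toward C5 may compete with the syn pathway. The fallback replaces elimination by radical deoxygenation; it sets out from 13 and returns at 18. 1,1′-Thiocarbonyldiimidazole (DMAP, toluene, 80 °C) should convert 13 into the 6β-O-(imidazol-1-ylcarbothioyl) derivative F5. Barton–McCombie reduction (Bu3SnH, AIBN, toluene, 100 °C) gives the 6-deoxy enone F6. LiN(i-Pr)2 then MeI gives the 4α-methyl enone F7, and NaN(SiMe3)2 then the Davis oxaziridine gives the 4α-hydroxy-4β-methyl enone F8. Hydrogenation of F8 (H2, Pd/C, EtOAc) gives 18.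

Step 15. The neopentylic axial 3α-hydroxyl may react too slowly with the mixed anhydride, and forcing the acylation (heat, nucleophilic catalyst) invites Z to E isomerisation of the angeloyl group to the tigloyl ester. The fallback builds the Z alkene on the ester; it sets out from 20 and returns at 23. Forced acylation of 20 with the non-isomerisable 2-[bis(2,2,2-trifluoroethoxy)phosphoryl]propanoic acid (DCC, DMAP, CH2Cl2) should give the 3α-O-phosphonopropanoate F9. Still–Gennari olefination (KN(SiMe3)2, 18-crown-6, THF, −78 °C; acetaldehyde), in which only the phosphonate carbon is deprotonated, should give the Z-configured ester 23.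

Further compounds

F1 | step 8 | (5β,6α,10β)-8,8-(ethylenedioxy)-6-hydroxy-11,12,13,15-tetranoreudesm-1-en-3-one | O=C1C=C[C@]2(C)CC3(OCCO3)C[C@H](O)[C@@H]2C1
F2 | step 8 | (10β)-8,8-(ethylenedioxy)-11,12,13,15-tetranoreudesma-1,5-dien-3-one | O=C1C=C[C@]2(C)CC3(OCCO3)CC=C2C1
F3 | step 8 | (4βH,10β)-8,8-(ethylenedioxy)-11,12,13-trinoreudesma-1,5-dien-3-one (4α-methyl) | O=C1C=C[C@]2(C)CC3(OCCO3)CC=C2[C@@H]1C
F4 | step 8 | (10β)-8,8-(ethylenedioxy)-4α-hydroxy-11,12,13-trinoreudesma-1,5-dien-3-one (4β-methyl) | O=C1C=C[C@]2(C)CC3(OCCO3)CC=C2[C@]1(C)O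
F5 | step 10 | 6β-O-(1H-imidazol-1-ylcarbothioyl) derivative of 13 | O=C1C=C[C@]2(C)CC3(OCCO3)C[C@@H](OC(=S)n3ccnc3)[C@H]2C1
F6 | step 10 | (5α,10β)-8,8-(ethylenedioxy)-11,12,13,15-tetranoreudesm-1-en-3-one | O=C1C=C[C@]2(C)CC3(OCCO3)CC[C@H]2C1
F7 | step 10 | (4βH,5α,10β)-8,8-(ethylenedioxy)-11,12,13-trinoreudesm-1-en-3-one (4α-methyl) | O=C1C=C[C@]2(C)CC3(OCCO3)CC[C@H]2[C@@H]1C
F8 | step 10 | (5α,10β)-8,8-(ethylenedioxy)-4α-hydroxy-11,12,13-trinoreudesm-1-en-3-one (4β-methyl) | O=C1C=C[C@]2(C)CC3(OCCO3)CC[C@H]2[C@]1(C)O
F9 | step 15 | (5α,10β)-3α-{2-[bis(2,2,2-trifluoroethoxy)phosphoryl]propanoyloxy}-4α-hydroxy-11,12,13-trinoreudesman-8-one (epimers at the phosphonate carbon) | CC(C(=O)O[C@@H]1CC[C@]2(C)CC(=O)CC[C@H]2[C@]1(C)O)P(=O)(OCC(F)(F)F)OCC(F)(F)F
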